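**Plan**

- Rings: A is the methoxy arene, B the para-phenylene, C the phenol ring, D the unsubstituted meta-phenylene. One ring (19-membered) must be built and there is no stereocentre.
- Cuts, in order: the phenol O–H is masked as a benzyl ether and the D–A bridge is taken back to a vinylene; both aryl–carbon bonds of that bridge are cut in one operation; the B–C bridge is cut as a Wittig alkene; the two diaryl ether C–O bonds are cut last.
- Enabling feature: the D–A bridge is a bare CH2–CH2 unit bonded only to two arene carbons (the ring A carbon para to OMe and the ring D carbon meta to the ether oxygen). It can therefore arrive whole as a 1,2-distannylethene that joins two aryl bromides.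
- Forward: A–O–B ether by SNAr and C–O–D ether by Chan–Lam coupling, union through the B–C bridge (Wittig, then diimide) to an open-chain dibromide, ring closure by double Stille coupling, one final hydrogenation.
- Stereochemistry: none to set; the alkene geometries (E/Z after the Wittig step, E in the macrocycle) vanish on reduction.

Key step: step 7

Remark: the Wittig product is carried on as an E/Z mixture, so its SMILES is written without alkene geometry. The two phenols, the fluoroaldehyde, the boronic acid and the distannane are taken as purchased.

**Route**

Step 1
Reactants: 1 5-bromo-2-methoxyphenol; 2 4-fluorobenzaldehyde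
Product: 3 4-(5-bromo-2-methoxyphenoxy)benzaldehyde
Conditions: K2CO3, DMF, 120 °C
Reagents that add atoms: none
Why: Nucleophilic aromatic substitution (SNAr), in which the para-formyl group activates the C–F carbon of 2 towards the phenol 1 deprotonated by K2CO3, while the unactivated C–Br bond of ring A is left alone.

Step 2
Reactants: 3 4-(5-bromo-2-methoxyphenoxy)benzaldehyde
Product: 4 [4-(5-bromo-2-methoxyphenoxy)phenyl]methanol
Conditions: NaBH4, MeOH/THF, 0 °C to rt
Reagents that add atoms: none
Why: Borohydride reduction of an aryl aldehyde, to which the aryl bromide and both ethers are inert.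

Step 3
Reactants: 4 [4-(5-bromo-2-methoxyphenoxy)phenyl]methanol
Product: 5 {[4-(5-bromo-2-methoxyphenoxy)phenyl]methyl}triphenylphosphonium bromide
Conditions: PPh3·HBr, MeCN, reflux
Reagents that add atoms: triphenylphosphine hydrobromide, SMILES Br.c1ccc(cc1)P(c1ccccc1)c1ccccc1
Why: Direct phosphonium salt formation from a benzylic alcohol, in which HBr activates the para-aryloxy-stabilised benzylic position and PPh3 captures it, so no separate benzyl bromide is needed.

Step 4
Reactants: 6 4-(benzyloxy)-3-hydroxybenzaldehyde; 7 3-bromophenylboronic acid
Product: 8 4-(benzyloxy)-3-(3-bromophenoxy)benzaldehyde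
Conditions: Cu(OAc)2 (1.5 equiv), pyridine, 4 Å MS, CH2Cl2, air, rt
Reagents that add atoms: none
Why: Chan–Lam oxidative C–O coupling of a phenol with an arylboronic acid, which runs at room temperature where copper does not insert into the C–Br bond, so ring D keeps its bromide and the aldehyde is tolerated.

Step 5
Reactants: 5 {[4-(5-bromo-2-methoxyphenoxy)phenyl]methyl}triphenylphosphonium bromide; 8 4-(benzyloxy)-3-(3-bromophenoxy)benzaldehyde
Product: 10 1-(benzyloxy)-2-(3-bromophenoxy)-4-{2-[4-(5-bromo-2-methoxyphenoxy)phenyl]ethenyl}benzene (E/Z mixture), via benzylidene phosphorane ylide 9 (not isolated)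
Conditions: K2CO3, 18-crown-6 (cat.), CH2Cl2, reflux
Reagents that add atoms: none
Why: Wittig olefination with a semi-stabilised benzylic ylide generated under mild solid–liquid phase-transfer conditions, which should join rings B and C through a CH=CH unit whose geometry is of no consequence because it is reduced in the next step.

Step 6
Reactants: 10 1-(benzyloxy)-2-(3-bromophenoxy)-4-{2-[4-(5-bromo-2-methoxyphenoxy)phenyl]ethenyl}benzene (E/Z mixture)
Product: 11 1-(benzyloxy)-2-(3-bromophenoxy)-4-{2-[4-(5-bromo-2-methoxyphenoxy)phenyl]ethyl}benzene (open-chain dibromide)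
Conditions: TsNHNH2 (excess), NaOAc, DME/H2O, reflux
Reagents that add atoms: none
Why: Diimide reduction, in which HN=NH released from the sulfonyl hydrazide transfers two hydrogens to the C=C bond in a concerted way and leaves both C–Br bonds and the benzyl ether intact, as catalytic hydrogenation over palladium would not.

Step 7
Reactants: 11 1-(benzyloxy)-2-(3-bromophenoxy)-4-{2-[4-(5-bromo-2-methoxyphenoxy)phenyl]ethyl}benzene; 12 (E)-1,2-bis(tributylstannyl)ethene
Product: 15 macrocyclic (E)-stilbene benzyl ether (19-membered ring; (E)-CH=CH bridge between ring D and ring A; ring C oxygen benzylated), via ring D vinylstannane 13 (not isolated), via ring A vinylstannane 14 (not isolated)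
Conditions: Pd[P(t-Bu)3]2 (20 mol %), CsF (4.4 equiv), 1,4-dioxane, 90 °C; 11 and 12 (1.0 equiv) co-added by syringe pump over 12 h, final ca. 2 mM
Reagents that add atoms: none
Why: This is a Stille cross-coupling run twice on one C2 linchpin: zerovalent palladium inserts into a C–Br bond (probably that of ring D, the less electron-rich one, first), fluoride-assisted transmetalation from one tin terminus and reductive elimination give the aryl vinylstannane 13 (or 14 if ring A reacts first), and a second oxidative addition at the remaining bromide is followed by intramolecular transmetalation and reductive elimination. The closest known reaction type is the stitching macrocyclisation of a bis-halide with a 1,2-bis(trialkylstannyl)ethene, and the same distannane is a standard partner of aryl dibromides in Stille polycondensation, which shows that both aryl–vinyl bonds form readily. The 19-membered ring closes in the second, intramolecular aryl–vinyl coupling through a 20-membered palladacycle, and both orders of bromide activation lead to the same ring. No stereocentre is formed, and the E geometry of 12 is carried into the bridge because Stille coupling proceeds with retention at both vinyl carbons. The step needs ring closure to win over chain growth and over capping of both bromides by two distannane molecules; this is secured by feeding 11 and 12 together, slowly and in equimolar amount, to an excess of active catalyst at high dilution, so that each dibromide meets one distannane and then only its own second terminus, helped by the two diaryl ether hinges that let the chain fold. Chemoselectivity is not at issue, because the bridge arrives complete, 11 carries no benzylic leaving group or carbonyl, and the benzyl and methyl ethers are inert to the catalyst.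

Step 8
Reactants: 15 macrocyclic (E)-stilbene benzyl ether
Product: 17 target macrocycle CNP0132125.0, via macrocyclic bibenzyl benzyl ether 16 (not isolated)
Conditions: H2 (1 atm), 10% Pd/C, EtOAc/MeOH, rt (after removal of tin residues over KF/silica)
Reagents that add atoms: none
Why: Catalytic hydrogenation over palladium on carbon, which should first saturate the stilbene C=C bond and then cleave the benzyl ether by hydrogenolysis, while the diaryl ethers and the methyl ether are stable.

**Compound list**

1 | 5-bromo-2-methoxyphenol | COc1ccc(Br)cc1O | starting material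
2 | 4-fluorobenzaldehyde | O=Cc1ccc(F)cc1 | starting material
3 | 4-(5-bromo-2-methoxyphenoxy)benzaldehyde | COc1ccc(Br)cc1Oc1ccc(C=O)cc1 | intermediate
4 | [4-(5-bromo-2-methoxyphenoxy)phenyl]methanol | COc1ccc(Br)cc1Oc1ccc(CO)cc1 | intermediate
5 | {[4-(5-bromo-2-methoxyphenoxy)phenyl]methyl}triphenylphosphonium bromide | COc1ccc(Br)cc1Oc1ccc(C[P+](c2ccccc2)(c2ccccc2)c2ccccc2)cc1.[Br-] | intermediate
6 | 4-(benzyloxy)-3-hydroxybenzaldehyde | O=Cc1ccc(OCc2ccccc2)c(O)c1 | starting material
7 | 3-bromophenylboronic acid | OB(O)c1cccc(Br)c1 | starting material
8 | 4-(benzyloxy)-3-(3-bromophenoxy)benzaldehyde | O=Cc1ccc(OCc2ccccc2)c(Oc2cccc(Br)c2)c1 | intermediate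
9 | {[4-(5-bromo-2-methoxyphenoxy)phenyl]methylidene}triphenylphosphorane (ylide, not isolated) | COc1ccc(Br)cc1Oc1ccc(C=P(c2ccccc2)(c2ccccc2)c2ccccc2)cc1 | intermediate
10 | 1-(benzyloxy)-2-(3-bromophenoxy)-4-{2-[4-(5-bromo-2-methoxyphenoxy)phenyl]ethenyl}benzene, E/Z mixture | COc1ccc(Br)cc1Oc1ccc(C=Cc2ccc(OCc3ccccc3)c(Oc3cccc(Br)c3)c2)cc1 | intermediate
11 | 1-(benzyloxy)-2-(3-bromophenoxy)-4-{2-[4-(5-bromo-2-methoxyphenoxy)phenyl]ethyl}benzene (open-chain dibromide; Br on ring A para to OMe, Br on ring D meta to O) | COc1ccc(Br)cc1Oc1ccc(CCc2ccc(OCc3ccccc3)c(Oc3cccc(Br)c3)c2)cc1 | intermediate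
12 | (E)-1,2-bis(tributylstannyl)ethene | CCCC[Sn](CCCC)(CCCC)/C=C/[Sn](CCCC)(CCCC)CCCC | starting material
13 | ring D vinylstannane: 11 in which the ring D bromide is replaced by (E)-2-(tributylstannyl)ethenyl, ring A bromide retained (not isolated) | COc1ccc(Br)cc1Oc1ccc(CCc2ccc(OCc3ccccc3)c(Oc3cccc(/C=C/[Sn](CCCC)(CCCC)CCCC)c3)c2)cc1 | intermediate
14 | ring A vinylstannane: 11 in which the ring A bromide is replaced by (E)-2-(tributylstannyl)ethenyl, ring D bromide retained (not isolated) | COc1ccc(/C=C/[Sn](CCCC)(CCCC)CCCC)cc1Oc1ccc(CCc2ccc(OCc3ccccc3)c(Oc3cccc(Br)c3)c2)cc1 | intermediate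
15 | macrocyclic (E)-stilbene benzyl ether: 19-membered ring, rings D and A joined by an (E)-CH=CH bridge, ring C oxygen benzylated | c1cc2cc(c1)/C=C/c1ccc(OC)c(c1)Oc1ccc(cc1)CCc1ccc(OCc3ccccc3)c(c1)O2 | intermediate
16 | macrocyclic bibenzyl benzyl ether: the O-benzyl ether of the target (not isolated in step 8) | COc1ccc2cc1Oc1ccc(cc1)CCc1ccc(OCc3ccccc3)c(c1)Oc1cccc(c1)CC2 | intermediate
17 | CNP0132125.0: 19-membered bis(bibenzyl) macrocycle with OMe on ring A and free OH on ring C | COc1ccc2cc1Oc1ccc(cc1)CCc1ccc(O)c(c1)Oc1cccc(c1)CC2 | target

**Step count**

Total: 8 steps. Longest linear sequence: 7 steps (steps 1, 2, 3, 5, 6, 7, 8); step 4 is a one-step branch.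

**Steps most likely to fail**

Step 7. The second aryl–vinyl coupling may go between molecules and not within one, giving chain growth. Both bromides of one molecule may also be capped by two separate distannane molecules, and strain in the E-configured ring may slow closure further. The fallback sets out from 11. A double Stille coupling with tributyl(vinyl)stannane (Pd[P(t-Bu)3]2, CsF, dioxane) should give the bis-styrene 1-(benzyloxy)-2-(3-ethenylphenoxy)-4-{2-[4-(5-ethenyl-2-methoxyphenoxy)phenyl]ethyl}benzene F1. Ring-closing metathesis of it (second-generation Grubbs catalyst RuCl2(=CHPh)(H2IMes)(PCy3), toluene, 80 °C, ca. 1 mM) closes the same bridge at its C=C bond with loss of ethene. That ring closure is unimolecular and reversible, so oligomers can be corrected. It rejoins the route at 15; any (Z)-isomer of 15 F2 formed alongside converges with 15 in step 8.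

Step 4. C–O bond formation on the ortho-alkoxy phenol may be slow, so that the boronic acid is consumed by protodeboronation and oxidative homocoupling before the coupling is complete. The fallback sets out from 6 and swaps the oxidative coupling for an Ullmann ether synthesis with 1-bromo-3-iodobenzene (CuI, N,N-dimethylglycine hydrochloride, Cs2CO3, 1,4-dioxane, 90 °C). Here the C–I bond should react well before the C–Br bond. It rejoins the route at 8 directly, so no compound beyond the list arises (F0).

Step 8. Tin or phosphine residues carried over from step 7 may poison the heterogeneous catalyst, so that saturation of the bridge or, more likely, hydrogenolysis of the benzyl ether stalls. The fallback sets out from 15 and needs no metal surface. Diimide (TsNHNH2, NaOAc, DME/H2O, reflux) should saturate the bridge and give 16, now isolated. BCl3 with pentamethylbenzene as cation scavenger (CH2Cl2, −78 °C) then cleaves the benzyl ether in the presence of the aryl methyl ether and rejoins the route at 17. No compound beyond the list arises (F0).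

**Further compounds**

F1 | step 7 | 1-(benzyloxy)-2-(3-ethenylphenoxy)-4-{2-[4-(5-ethenyl-2-methoxyphenoxy)phenyl]ethyl}benzene | COc1ccc(C=C)cc1Oc1ccc(CCc2ccc(OCc3ccccc3)c(Oc3cccc(C=C)c3)c2)cc1
F2 | step 7 | (Z)-isomer of 15, macrocyclic (Z)-stilbene benzyl ether | c1cc2cc(c1)/C=C\c1ccc(OC)c(c1)Oc1ccc(cc1)CCc1ccc(OCc3ccccc3)c(c1)O2
F0 | step 4 | none | none
F0 | step 8 | none | none
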